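Retrosynthesis (eudesmane numbering): cut C5–OOH by an ene reaction that moves the double bond back to C4=C5. Then cut the two acyl groups, close the C12 ester back to the 8β,12-lactone, cut C11=C13 and C7–C11, lift C4 with its methyl C15 out of ring A, and last cut C3–C5 and C1–C10.
Forward: ring B is bought as a cyclohexanone and a cyclopentene (C1, C2, C3, C5, C10) is closed on it. A temporary cyclopropane C3–C4–C5 is added and its shared bond C3–C5 is broken, which turns the five-membered ring into ring A. A temporary γ-lactone (C7, C8, O, C12, C11) is then built on ring B and opened again.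
Enabling feature: in ring A the oxygenated C3, the carbon C4 that bears only C15, and the ring-fusion carbon C5 form an allyl triad. Without C4 this triad is the enol ether C3(OMe)=C5 of a hydrindane. A cyclopropyl-to-allyl cation opening puts C4–C15 exactly between C3 and C5 and leaves the tetrasubstituted C4=C5 bond that the last step needs.
Stereochemistry: C10 comes from (R)-1-phenylethylamine, and the racemic ketone converges. C3, C8 and C5 are set by attack anti to the angular C10 methyl (hydride, hydride, singlet oxygen). C7 is set by equilibration next to the C8 ketone and is then locked cis to C8–O by the lactone.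

Key step: step 3

Remark: eudesmane numbering (C1 to C15) is used for all intermediates, also before all carbons are in place, and β is the face of the angular methyl on C10. The starting cyclohexanone is taken as the commercial racemate.

Step 1
Reactants: 1 (±)-7-methyl-1,4-dioxaspiro[4.5]decan-8-one; 2 (R)-1-phenylethylamine; 3 methyl acrylate
Product: 6 methyl 3-[(7R)-7-methyl-8-oxo-1,4-dioxaspiro[4.5]decan-7-yl]propanoate, via ketimine 4 (not isolated), via alkylated ketimine 5 (not isolated)
Conditions: 1 + 2, TsOH (cat.), toluene, Dean–Stark, reflux; then 3, THF, 50 °C; then 20% aq AcOH, rt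
Reagents that add atoms: water, O
Why: Deracemising Michael alkylation of a chiral ketimine, in which 4 reacts through its more substituted secondary enamine tautomer where C10 is planar so that both enantiomers of 1 converge, and the (R)-phenylethyl group shields one face in the cyclic aza-ene-like transition state, which should set the quaternary C10 (10β-methyl series) before mild hydrolysis returns the auxiliary without touching the dioxolane.

Step 2
Reactants: 6 methyl 3-[(7R)-7-methyl-8-oxo-1,4-dioxaspiro[4.5]decan-7-yl]propanoate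
Product: 7 (7aR)-3-methoxy-7a-methyl-1,2,4,5,7,7a-hexahydrospiro[indene-6,2'-[1,3]dioxolane] (hydrindene enol ether C3(OMe)=C5)
Conditions: TiCl3, LiAlH4, Et3N, DME, reflux, slow addition of 6; aq K2CO3 work-up
Reagents that add atoms: none
Why: The McMurry keto ester cyclisation with low-valent titanium joins the ketone carbon C5 and the ester carbon C3 in a five-membered ring and stops at the enol ether, so the C3=C5 double bond should be placed regiospecifically, no stereocentre is made, C10 is untouched, and the amine buffer and basic work-up protect the dioxolane and the enol ether.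

Step 3
Reactants: 7 hydrindene enol ether; 8 1,1-dichloroethane
Product: 10 8,8-ethylenedioxy-11,12,13-trinoreudesm-4-en-3-one (10β-methyl), via chlorocyclopropane 9 (not isolated)
Conditions: 8, n-BuLi, Et2O, −40 to 0 °C; then NaHCO3, H2O–dioxane, 70 °C
Reagents that add atoms: water, O
Why: 1,1-Dichloroethyllithium loses LiCl and the chloro(methyl)carbenoid adds in a concerted [2+1] cheletropic closure to the only, very electron-rich double bond C3=C5 of 7 from the α face anti to the angular C10 methyl, which closes the temporary cyclopropane C3–C4–C5 of 9. In 9 the chloride that lies over the five-membered ring leaves while the shared bond C3–C5 opens in a disrotatory two-electron electrocyclic process (cyclopropyl to allyl cation, Woodward–Hoffmann–DePuy rule) pushed by the methoxy group on C3, so the cyclopentane (C1, C2, C3, C5, C10) becomes the cyclohexene ring A with C4 and its methyl C15 inserted between C3 and C5. Water adds to the 1-methoxyallyl (oxocarbenium) cation at C3 and methanol leaves, which should give the 4-methyl-4-en-3-one while the bicarbonate buffer keeps the dioxolane. The closest known reaction type is the one-carbon ring enlargement of cyclic enol ethers and silyl enol ethers through their halocarbene adducts to 2-halo- or 2-methylcycloalk-2-enones. The three cyclopropane stereocentres are transient and vanish in the planar enone, so no lasting stereocentre is made and C10 is not touched. The step needs site selectivity, which is secured because the double bond sits exactly where the carbon must go, and it needs the chlorine on the ring side of the cyclopropane, which rests on the usual preference of chloro(alkyl)carbenes to turn the polarisable halogen toward the ring and the larger methyl outward.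

Step 4
Reactants: 10 8,8-ethylenedioxy-11,12,13-trinoreudesm-4-en-3-one
Product: 11 8,8-ethylenedioxy-11,12,13-trinoreudesm-4-en-3β-ol
Conditions: NaBH4, CeCl3·7H2O, MeOH, −20 °C
Reagents that add atoms: none
Why: The Luche reduction should give clean 1,2-addition with hydride entering axially from the α face opposite to the angular C10 methyl, as is usual for 4-en-3-ones of 10β-methyl decalins, which sets the pseudo-equatorial 3β-alcohol and leaves the dioxolane alone.

Step 5
Reactants: 11 8,8-ethylenedioxy-11,12,13-trinoreudesm-4-en-3β-ol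
Product: 12 3β-(tert-butyldimethylsilyloxy)-8,8-ethylenedioxy-11,12,13-trinoreudesm-4-ene
Conditions: TBSCl, imidazole, DMF, rt
Reagents that add atoms: tert-butyldimethylsilyl chloride, CC(C)(C)[Si](C)(C)Cl
Why: Standard silylation with retention at C3 masks the allylic alcohol against the amide bases, hydride and hydroxide of steps 7 to 10.

Step 6
Reactants: 12 3β-(tert-butyldimethylsilyloxy)-8,8-ethylenedioxy-11,12,13-trinoreudesm-4-ene
Product: 13 3β-(tert-butyldimethylsilyloxy)-11,12,13-trinoreudesm-4-en-8-one
Conditions: PPTS, acetone–H2O, 55 °C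
Reagents that add atoms: water, O
Why: Mild acid-catalysed ketal hydrolysis should free the C8 ketone, because PPTS is too weak to cleave or ionise the secondary allylic silyl ether and the C4=C5 bond is too remote from C8 to move into conjugation.

Step 7
Reactants: 13 3β-(tert-butyldimethylsilyloxy)-11,12,13-trinoreudesm-4-en-8-one; 14 methyl bromoacetate
Product: 17 methyl 3β-(tert-butyldimethylsilyloxy)-8-oxo-13-noreudesm-4-en-12-oate (7β side chain), via lithium enolate 15 (not isolated), via 7α-epimer 16 (not isolated)
Conditions: LDA, THF, −78 °C; then 14, DMPU, −78 to −20 °C; then NaOMe (cat.), MeOH, rt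
Reagents that add atoms: none
Why: In this kinetic enolate alkylation (SN2 on the α-bromo ester) LDA should deprotonate C7 rather than the neopentyl C9, and the axial 7α product of stereoelectronic attack is then equilibrated by methoxide through the C8 enolate to the equatorial 7β side chain.

Step 8
Reactants: 17 methyl 3β-(tert-butyldimethylsilyloxy)-8-oxo-13-noreudesm-4-en-12-oate
Product: 19 3β-(tert-butyldimethylsilyloxy)-13-noreudesm-4-en-8β,12-olide (cis-fused), via hydroxy ester 18 (not isolated)
Conditions: NaBH4, MeOH, 0 °C to rt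
Reagents that add atoms: none
Why: Borohydride should attack the C8 ketone from the α face because the axial β approach is blocked by the syn-axial C10 methyl, and the axial 8β-alkoxide closes on the neighbouring ester (5-exo-trig lactonisation) to the cis-fused γ-lactone that locks C7 and C8 in the cis relation of the target.

Step 9
Reactants: 19 3β-(tert-butyldimethylsilyloxy)-13-noreudesm-4-en-8β,12-olide
Product: 21 13-(dimethylamino)-3β-(tert-butyldimethylsilyloxy)-11βH-eudesm-4-en-8β,12-olide, via lactone enolate 20 (not isolated)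
Conditions: LDA, THF, −78 °C; then CH2=NMe2+ I− (Eschenmoser's salt), −78 °C to rt
Reagents that add atoms: N,N-dimethylmethyleneiminium iodide, C=[N+](C)C.[I-]
Why: Mannich aminomethylation of the lactone enolate brings in C13 from the convex face of the cis-fused bicycle, the new C11 centre is erased later, and the amine is kept on purpose as a mask of the acrylate during the basic ring opening.

Step 10
Reactants: 21 13-(dimethylamino)-3β-(tert-butyldimethylsilyloxy)-11βH-eudesm-4-en-8β,12-olide
Product: 24 methyl 8β-hydroxy-3β-(tert-butyldimethylsilyloxy)eudesma-4,11(13)-dien-12-oate, via potassium carboxylate 22 (not isolated), via ammonium iodide 23 (not isolated)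
Conditions: KOH (1.1 equiv), MeOH–H2O, rt; evaporate; then MeI (excess), K2CO3, DMF, rt
Reagents that add atoms: potassium hydroxide, [K+].[OH-]; iodomethane, CI
Why: Saponification by acyl–oxygen cleavage keeps the C8–O bond and its configuration, and iodomethane then alkylates the carboxylate (SN2) and quaternises the amine so that a Hofmann-type E1cB elimination with carbonate should unveil the C11=C13 acrylate, with no acid present that could close the lactone again.

Step 11
Reactants: 24 methyl 8β-hydroxy-3β-(tert-butyldimethylsilyloxy)eudesma-4,11(13)-dien-12-oate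
Product: 25 methyl 8β-acetoxy-3β-(tert-butyldimethylsilyloxy)eudesma-4,11(13)-dien-12-oate
Conditions: Ac2O, DMAP, Et3N, CH2Cl2, rt
Reagents that add atoms: acetic anhydride, CC(=O)OC(C)=O
Why: DMAP-catalysed acetylation should acylate the hindered axial 8β-alcohol with retention and removes for good the possibility of relactonisation.

Step 12
Reactants: 25 methyl 8β-acetoxy-3β-(tert-butyldimethylsilyloxy)eudesma-4,11(13)-dien-12-oate
Product: 26 methyl 8β-acetoxy-3β-hydroxyeudesma-4,11(13)-dien-12-oate
Conditions: HF·pyridine, THF, 0 °C to rt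
Reagents that add atoms: none
Why: Fluoride-driven cleavage of the silyl ether in the pyridine-buffered medium should spare the acetate, the methyl ester and the acrylate, is not basic enough for acyl migration, and leaves C3 unchanged.

Step 13
Reactants: 26 methyl 8β-acetoxy-3β-hydroxyeudesma-4,11(13)-dien-12-oate
Product: 27 methyl 8β-acetoxy-3β-isobutyryloxyeudesma-4,11(13)-dien-12-oate
Conditions: isobutyryl chloride, pyridine, DMAP (cat.), CH2Cl2, 0 °C
Reagents that add atoms: isobutyryl chloride, CC(C)C(=O)Cl
Why: O-acylation of the only free hydroxyl group proceeds at oxygen and therefore with retention at C3.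

Step 14
Reactants: 27 methyl 8β-acetoxy-3β-isobutyryloxyeudesma-4,11(13)-dien-12-oate
Product: 28 methyl 8β-acetoxy-5α-hydroperoxy-3β-isobutyryloxyeudesma-4(15),11(13)-dien-12-oate (target)
Conditions: O2, tetraphenylporphyrin (cat.), visible light, CH2Cl2, −20 °C
Reagents that add atoms: dioxygen, O=O
Why: The Schenck ene reaction, which copies the presumed biogenesis of the hydroperoxide, should engage only the electron-rich tetrasubstituted C4=C5 bond and not the acrylate, attack from the α face anti to the angular C10 methyl to set 5α, and take a hydrogen from the C15 methyl that is geminal to the acyloxy-bearing C3 (geminal selectivity next to an allylic heteroatom, with H3 deactivated by the ester), so that the double bond moves to C4=C15.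

Compound list
1 | (±)-7-methyl-1,4-dioxaspiro[4.5]decan-8-one | CC1CC2(CCC1=O)OCCO2 | starting material
2 | (R)-1-phenylethylamine | C[C@@H](N)c1ccccc1 | starting material
3 | methyl acrylate | C=CC(=O)OC | starting material
4 | N-[(R)-1-phenylethyl] ketimine of 1 (both C10 epimers, in equilibrium through the enamine) | CC1CC2(CCC1=N[C@H](C)c1ccccc1)OCCO2 | intermediate
5 | C10-alkylated ketimine (10R) | COC(=O)CC[C@]1(C)CC2(CCC1=N[C@H](C)c1ccccc1)OCCO2 | intermediate
6 | methyl 3-[(7R)-7-methyl-8-oxo-1,4-dioxaspiro[4.5]decan-7-yl]propanoate | COC(=O)CC[C@]1(C)CC2(CCC1=O)OCCO2 | intermediate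
7 | (7aR)-3-methoxy-7a-methyl-1,2,4,5,7,7a-hexahydrospiro[indene-6,2'-[1,3]dioxolane] | COC1=C2CCC3(C[C@@]2(C)CC1)OCCO3 | intermediate
8 | 1,1-dichloroethane | CC(Cl)Cl | starting material
9 | chlorocyclopropane: C4(Cl)(CH3) bridges C3 and C5 of 7 on the α face, chlorine over the five-membered ring, methoxy on C3 | CO[C@@]12CC[C@]3(C)CC4(OCCO4)CC[C@@]13[C@]2(C)Cl | intermediate
10 | 8,8-ethylenedioxy-11,12,13-trinoreudesm-4-en-3-one | O=C1CC[C@]2(C)CC3(CCC2=C1C)OCCO3 | intermediate
11 | 8,8-ethylenedioxy-11,12,13-trinoreudesm-4-en-3β-ol | CC1=C2CCC3(OCCO3)C[C@@]2(C)CC[C@@H]1O | intermediate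
12 | 3β-(tert-butyldimethylsilyloxy)-8,8-ethylenedioxy-11,12,13-trinoreudesm-4-ene | CC1=C2CCC3(OCCO3)C[C@@]2(C)CC[C@@H]1O[Si](C)(C)C(C)(C)C | intermediate
13 | 3β-(tert-butyldimethylsilyloxy)-11,12,13-trinoreudesm-4-en-8-one | CC1=C2CCC(=O)C[C@@]2(C)CC[C@@H]1O[Si](C)(C)C(C)(C)C | intermediate
14 | methyl bromoacetate | COC(=O)CBr | starting material
15 | lithium 7-en-8-olate of 13 | [Li]OC1=CCC2=C(C)[C@@H](O[Si](C)(C)C(C)(C)C)CC[C@]2(C)C1 | intermediate
16 | 7α-epimer of 17 | COC(=O)C[C@@H]1CC2=C(C)[C@@H](O[Si](C)(C)C(C)(C)C)CC[C@]2(C)CC1=O | intermediate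
17 | methyl 3β-(tert-butyldimethylsilyloxy)-8-oxo-13-noreudesm-4-en-12-oate | COC(=O)C[C@H]1CC2=C(C)[C@@H](O[Si](C)(C)C(C)(C)C)CC[C@]2(C)CC1=O | intermediate
18 | methyl 8β-hydroxy-3β-(tert-butyldimethylsilyloxy)-13-noreudesm-4-en-12-oate | COC(=O)C[C@H]1CC2=C(C)[C@@H](O[Si](C)(C)C(C)(C)C)CC[C@]2(C)C[C@H]1O | intermediate
19 | 3β-(tert-butyldimethylsilyloxy)-13-noreudesm-4-en-8β,12-olide | O=C1C[C@H]2CC3=C(C)[C@@H](O[Si](C)(C)C(C)(C)C)CC[C@]3(C)C[C@H]2O1 | intermediate
20 | lithium enolate of lactone 19 | [Li]OC1=C[C@H]2CC3=C(C)[C@@H](O[Si](C)(C)C(C)(C)C)CC[C@]3(C)C[C@H]2O1 | intermediate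
21 | 13-(dimethylamino)-3β-(tert-butyldimethylsilyloxy)-11βH-eudesm-4-en-8β,12-olide | O=C1[C@H](CN(C)C)[C@H]2CC3=C(C)[C@@H](O[Si](C)(C)C(C)(C)C)CC[C@]3(C)C[C@H]2O1 | intermediate
22 | potassium 13-(dimethylamino)-8β-hydroxy-3β-(tert-butyldimethylsilyloxy)eudesm-4-en-12-oate | O=C([O-])[C@H](CN(C)C)[C@H]1CC2=C(C)[C@@H](O[Si](C)(C)C(C)(C)C)CC[C@]2(C)C[C@H]1O.[K+] | intermediate
23 | methyl 8β-hydroxy-13-(trimethylammonio)-3β-(tert-butyldimethylsilyloxy)eudesm-4-en-12-oate iodide | COC(=O)[C@H](C[N+](C)(C)C)[C@H]1CC2=C(C)[C@@H](O[Si](C)(C)C(C)(C)C)CC[C@]2(C)C[C@H]1O.[I-] | intermediate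
24 | methyl 8β-hydroxy-3β-(tert-butyldimethylsilyloxy)eudesma-4,11(13)-dien-12-oate | C=C(C(=O)OC)[C@H]1CC2=C(C)[C@@H](O[Si](C)(C)C(C)(C)C)CC[C@]2(C)C[C@H]1O | intermediate
25 | methyl 8β-acetoxy-3β-(tert-butyldimethylsilyloxy)eudesma-4,11(13)-dien-12-oate | C=C(C(=O)OC)[C@H]1CC2=C(C)[C@@H](O[Si](C)(C)C(C)(C)C)CC[C@]2(C)C[C@H]1OC(C)=O | intermediate
26 | methyl 8β-acetoxy-3β-hydroxyeudesma-4,11(13)-dien-12-oate | C=C(C(=O)OC)[C@H]1CC2=C(C)[C@@H](O)CC[C@]2(C)C[C@H]1OC(C)=O | intermediate
27 | methyl 8β-acetoxy-3β-isobutyryloxyeudesma-4,11(13)-dien-12-oate | C=C(C(=O)OC)[C@H]1CC2=C(C)[C@@H](OC(=O)C(C)C)CC[C@]2(C)C[C@H]1OC(C)=O | intermediate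
28 | methyl 8β-acetoxy-5α-hydroperoxy-3β-isobutyryloxyeudesma-4(15),11(13)-dien-12-oate | C=C(C(=O)OC)[C@H]1C[C@@]2(OO)C(=C)[C@@H](OC(=O)C(C)C)CC[C@]2(C)C[C@H]1OC(C)=O | target

Total step count: 14. Longest linear sequence: 14 steps, from 1 to 28.

The three steps most likely to fail are steps 3, 2 and 10.

Step 3 (key step). Chloro(methyl)carbene can rearrange to vinyl chloride faster than it adds to the hindered tetrasubstituted double bond. The part of the adduct whose chlorine points away from the five-membered ring cannot open in the allowed disrotatory sense and would be lost. The fallback sets out from 7 and comes back at 10, and it separates the insertion of C4 from the arrival of C15. Dibromocarbene (CHBr3, KOtBu, pentane, 0 °C) has no competing hydrogen shift and should give the dibromocyclopropane F1, in which one bromine always lies over the five-membered ring whatever the approach. AgNO3 in aqueous acetone should open it to the 4-bromo enone F2. A Stille coupling with Me4Sn (Pd(PPh3)4, CuI, DMF, 60 °C) then puts the C15 methyl on C4 and gives 10.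

Step 2. The hindered ketone next to the quaternary C10 may simply be reduced. The coupling may also stop at the ketol stage, or the Lewis-acidic titanium salts may strip the dioxolane or hydrolyse the enol ether. The fallback sets out from ketimine 4 and comes back at 10, and it closes the five-membered ring by a ketyl addition instead of a carbonyl coupling. Acrylonitrile in place of methyl acrylate should give the cyanoethylated ketimine F3 and, after aqueous acetic acid, the keto nitrile F4. Zn, Me3SiCl and 2,6-lutidine in refluxing THF (reductive 5-exo-dig ketone–nitrile cyclisation, then aqueous work-up) should give the cis-fused ketol F5. SOCl2 in pyridine can eliminate only toward C6 and gives the hydrindenone F6. A 1,4-hydrosilylation (Et3SiH, RhCl(PPh3)3, benzene, 50 °C) then gives the regiodefined triethylsilyl enol ether F7. This compound is taken through the carbene conditions of step 3, and the silyloxy chlorocyclopropane F8 loses Et3SiCl on warming and joins the route at 10.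

Step 10. The cis hydroxy ester can close back to the lactone during the esterification or while it waits for the slow acetylation of the axial alcohol. The amine can also leave too early, so that hydroxide or methoxide adds to the unmasked acrylate. The fallback sets out from 21 and comes back at 25, and it opens the lactone by reduction so that no hydroxy ester is ever present.

- MeI gives the lactone methiodide F9, and aqueous NaHCO3 gives the α-methylene lactone F10.
- DIBAL-H (CH2Cl2, −78 to 0 °C) gives the 8β,12-diol F11.
- Ac2O with DMAP gives the diacetate F12.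
- Brief K2CO3 in MeOH at 0 °C removes only the primary allylic acetate and gives the 8β-acetoxy allylic alcohol F13.
- MnO2 gives the enal F14.
- Pinnick oxidation (NaClO2, NaH2PO4, 2-methyl-2-butene) gives the acrylic acid F15.
- Me3SiCHN2 in MeOH–toluene gives 25.

Further compounds
F1 | step 3 | dibromocyclopropane (4,4-dibromo analogue of 9) | CO[C@@]12CC[C@]3(C)CC4(OCCO4)CC[C@@]13C2(Br)Br
F2 | step 3 | 4-bromo-8,8-ethylenedioxy-11,12,13,15-tetranoreudesm-4-en-3-one | O=C1CC[C@]2(C)CC3(CCC2=C1Br)OCCO3
F3 | step 2 | cyanoethylated ketimine (10R) | N#CCC[C@]1(C)CC2(CCC1=N[C@H](C)c1ccccc1)OCCO2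
F4 | step 2 | 3-[(7R)-7-methyl-8-oxo-1,4-dioxaspiro[4.5]decan-7-yl]propanenitrile | N#CCC[C@]1(C)CC2(CCC1=O)OCCO2
F5 | step 2 | cis-fused ketol (5β-hydroxy-10β-methyl hydrindan-3-one 8-ketal) | O=C1CC[C@]2(C)CC3(OCCO3)CC[C@]12O
F6 | step 2 | hydrindenone with C5=C6 conjugated to the C3 ketone | O=C1CC[C@]2(C)CC3(OCCO3)CC=C12
F7 | step 2 | triethylsilyl enol ether C3(OSiEt3)=C5 (silyl analogue of 7) | CC[Si](CC)(CC)OC1=C2CCC3(C[C@@]2(C)CC1)OCCO3
F8 | step 2 | silyloxy chlorocyclopropane (silyl analogue of 9) | CC[Si](CC)(CC)O[C@@]12CC[C@]3(C)CC4(OCCO4)CC[C@@]13[C@]2(C)Cl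
F9 | step 10 | methiodide of lactone 21 | O=C1[C@H](C[N+](C)(C)C)[C@H]2CC3=C(C)[C@@H](O[Si](C)(C)C(C)(C)C)CC[C@]3(C)C[C@H]2O1.[I-]
F10 | step 10 | 3β-(tert-butyldimethylsilyloxy)eudesma-4,11(13)-dien-8β,12-olide | O=C1C(=C)[C@H]2CC3=C(C)[C@@H](O[Si](C)(C)C(C)(C)C)CC[C@]3(C)C[C@H]2O1
F11 | step 10 | 3β-(tert-butyldimethylsilyloxy)eudesma-4,11(13)-diene-8β,12-diol | C=C(CO)[C@H]1CC2=C(C)[C@@H](O[Si](C)(C)C(C)(C)C)CC[C@]2(C)C[C@H]1O
F12 | step 10 | 8β,12-diacetate of F11 | C=C(COC(C)=O)[C@H]1CC2=C(C)[C@@H](O[Si](C)(C)C(C)(C)C)CC[C@]2(C)C[C@H]1OC(C)=O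
F13 | step 10 | 8β-acetoxy-3β-(tert-butyldimethylsilyloxy)eudesma-4,11(13)-dien-12-ol | C=C(CO)[C@H]1CC2=C(C)[C@@H](O[Si](C)(C)C(C)(C)C)CC[C@]2(C)C[C@H]1OC(C)=O
F14 | step 10 | 8β-acetoxy-3β-(tert-butyldimethylsilyloxy)eudesma-4,11(13)-dien-12-al | C=C(C=O)[C@H]1CC2=C(C)[C@@H](O[Si](C)(C)C(C)(C)C)CC[C@]2(C)C[C@H]1OC(C)=O
F15 | step 10 | 8β-acetoxy-3β-(tert-butyldimethylsilyloxy)eudesma-4,11(13)-dien-12-oic acid | C=C(C(=O)O)[C@H]1CC2=C(C)[C@@H](O[Si](C)(C)C(C)(C)C)CC[C@]2(C)C[C@H]1OC(C)=O
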